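**Retrosynthetic overview**
- Mururin C comes from its triacetate by methanolysis of two aryl acetates and one alkyl acetate; the skeleton is not changed.
- The furan ring (O1, C2, C3, C3a, C7a) of the triacetate comes from the pyrylium ring of a 2-arylchromenylium chloride by oxidation with H2O2: oxygen is inserted between old C2 and C3, the old C4–C2 bond (benzofuran C3–C2) closes the furan, and old C3 is pushed out as the 3-CHO carbon.
- The pyrylium ring comes from acid condensation of 5-(3-hydroxypropyl)-o-vanillin (ring A, O1, C4) with 3,4-diacetoxy-5-methoxyacetophenone (ring B, C2, C3).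
- The aldehyde comes from dihydroconiferyl alcohol and formaldehyde; the ketone comes from acetovanillone by iodination, hydroxylation and acetylation.
- Feature and ring order: the strategy rests on the 2-aryl-3-formyl furan ring, whose C2, C3 and formyl carbon are the three-carbon bridge of a C6–C3–C6 unit and map onto C2, C4 and C3 of a flavylium ring. Both benzene rings are bought, the pyrylium ring is closed in step 5, and it is contracted to the furan ring in step 6.

Key step: step 6

Remark on the chemistry: the target is achiral, so no stereocentre has to be set. The chromenylium salt is carried as its crude chloride. Acetic anhydride is added at the end of step 5 because HCl/AcOH alone cannot be trusted to acetylate the chain fully or to leave every aryl acetate intact.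

**Route**

Step 1
Reactants: 1 dihydroconiferyl alcohol [4-(3-hydroxypropyl)-2-methoxyphenol]; 2 paraformaldehyde (formaldehyde source)
Product: 3 2-hydroxy-5-(3-hydroxypropyl)-3-methoxybenzaldehyde
Conditions: MgCl2 (3 equiv), Et3N (6 equiv), (CH2O)n (8 equiv), MeCN, reflux; then 1 M HCl
Reagents that add atoms: formaldehyde as paraformaldehyde (compound 2), C=O
Why: Casnati–Skattebøl ortho-formylation, in which the magnesium phenoxide directs formaldehyde to the only free position ortho to the phenol and a second formaldehyde oxidises the resulting salicyl alkoxide by hydride transfer, while the primary alcohol is only carried as its magnesium alkoxide (hence the raised MgCl2 and base charges).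

Step 2
Reactants: 4 acetovanillone [1-(4-hydroxy-3-methoxyphenyl)ethanone]
Product: 5 1-(4-hydroxy-3-iodo-5-methoxyphenyl)ethanone
Conditions: NIS (1.05 equiv), TsOH·H2O (10 mol%), MeCN, rt
Reagents that add atoms: N-iodosuccinimide, O=C1CCC(=O)N1I
Why: Electrophilic aromatic iodination directed by the free phenol to its single open ortho position, the para position being blocked by the acetyl group.

Step 3
Reactants: 5 1-(4-hydroxy-3-iodo-5-methoxyphenyl)ethanone
Product: 6 1-(3,4-dihydroxy-5-methoxyphenyl)ethanone
Conditions: 4 M aq. NaOH, CuSO4·5H2O (10 mol%), reflux, N2; then HCl to pH 2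
Reagents that add atoms: sodium hydroxide, [Na+].[OH-]
Why: Copper-catalysed Ullmann-type hydroxylation of an aryl iodide ortho to a phenoxide, the reaction type that turns 5-iodovanillin into 5-hydroxyvanillin, with the ketone protected from aldol chemistry as a vinylogous carboxylate and the catecholate protected by exclusion of air.

Step 4
Reactants: 6 1-(3,4-dihydroxy-5-methoxyphenyl)ethanone
Product: 7 5-acetyl-3-methoxy-1,2-phenylene diacetate (3,4-diacetoxy-5-methoxyacetophenone)
Conditions: Ac2O (3 equiv), pyridine, DMAP (cat.), 0 °C to rt
Reagents that add atoms: acetic anhydride, CC(=O)OC(C)=O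
Why: Nucleophile-catalysed O-acetylation of both phenols, which masks the catechol against oxidation and makes ring B electron-poor for the key step.

Step 5
Reactants: 3 2-hydroxy-5-(3-hydroxypropyl)-3-methoxybenzaldehyde; 7 5-acetyl-3-methoxy-1,2-phenylene diacetate
Product: 9 2-(3,4-diacetoxy-5-methoxyphenyl)-6-(3-acetoxypropyl)-8-methoxychromenylium chloride, via 6-(3-hydroxypropyl)chromenylium chloride 8 (not isolated)
Conditions: dry HCl (g), AcOH, 0 °C to rt; then Ac2O (6 equiv), rt; Et2O (precipitation)
Reagents that add atoms: hydrogen chloride, Cl; acetic anhydride, CC(=O)OC(C)=O; acetic acid (solvent, shares in the chain acetylation), CC(=O)O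
Why: Acid-catalysed aldol condensation of the aryl methyl ketone with the salicylaldehyde and cyclodehydration onto the free ortho phenol is the classical flavylium salt synthesis, and acetic anhydride added only after the condensation consumes the water of reaction, completes the Fischer-type acetylation of the chain and restores any aryl acetate lost to acidolysis.

Step 6
Reactants: 9 2-(3,4-diacetoxy-5-methoxyphenyl)-6-(3-acetoxypropyl)-8-methoxychromenylium chloride
Product: 12 Mururin C triacetate (2-(3,4-diacetoxy-5-methoxyphenyl)-5-(3-acetoxypropyl)-7-methoxybenzofuran-3-carbaldehyde), via 2-hydroperoxy-2H-chromene 10 (not isolated), via aroyl ester aldehyde 11 (not isolated)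
Conditions: 30% aq. H2O2 (1.1 equiv), AcOH–H2O 4:1, 0 °C to rt; then NaOAc (2 equiv), 40 °C
Reagents that add atoms: hydrogen peroxide, OO
Why: Hydrogen peroxide adds to C2, the oxocarbenium carbon of the pyrylium ring, to give the racemic hydroperoxide 10, whose vinylic C3 shifts from C2 to the proximal peroxide oxygen with loss of hydroxide (Criegee rearrangement, the Baeyer–Villiger manifold); water opens the resulting cyclic dioxacarbenium ion to the aroyl ester 11 of the (2-hydroxyaryl)acetaldehyde. The enol of 11 then attacks the ester carbonyl (old C2) through its benzylic carbon (old C4) in a 5-exo-trig (enol-exo) closure, and loss of water from the cyclic hemiketal gives the aromatic furan with old C3 left as the 3-formyl group. The closest known reaction type is the hydrogen peroxide oxidation of flavylium salts to 3-acyl-2-arylbenzofurans by this same ring contraction; the 3-unsubstituted salt ending at the carbaldehyde is its less thoroughly tested member. No stereocentre survives, because the only one formed, C2 of 10, is racemic and becomes the trigonal ester carbon. The step needs C3 rather than aryl migration (aryl migration would end in a coumarin and a phenol), which the two acetoxy groups secure by making ring B a poor migrating group while the C3=C4 bond is an electron-rich ortho-alkoxystyrene. It also needs the new aldehyde and the catechol to escape further oxidation, which the near-stoichiometric peroxide charge at low temperature and the acetate masking provide.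

Step 7
Reactants: 12 Mururin C triacetate
Product: 13 Mururin C [2-(3,4-dihydroxy-5-methoxyphenyl)-5-(3-hydroxypropyl)-7-methoxybenzofuran-3-carbaldehyde]
Conditions: K2CO3 (4 equiv), degassed MeOH, Ar, 0 °C to rt; then 1 M HCl to pH 4
Reagents that add atoms: none
Why: Base-mediated transesterification (methanolysis) removes the two aryl acetates and the primary acetate, while the formyl group, a non-enolisable vinylogous formate, is untouched and degassed solvent with an acidic quench keeps the catecholate from air oxidation.

**Compound list**
1 | dihydroconiferyl alcohol, 4-(3-hydroxypropyl)-2-methoxyphenol | COc1cc(CCCO)ccc1O | starting material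
2 | paraformaldehyde (formaldehyde) | C=O | starting material
3 | 2-hydroxy-5-(3-hydroxypropyl)-3-methoxybenzaldehyde | COc1cc(CCCO)cc(C=O)c1O | intermediate
4 | acetovanillone, 1-(4-hydroxy-3-methoxyphenyl)ethanone | CC(=O)c1ccc(O)c(OC)c1 | starting material
5 | 1-(4-hydroxy-3-iodo-5-methoxyphenyl)ethanone | CC(=O)c1cc(I)c(O)c(OC)c1 | intermediate
6 | 1-(3,4-dihydroxy-5-methoxyphenyl)ethanone | CC(=O)c1cc(O)c(O)c(OC)c1 | intermediate
7 | 5-acetyl-3-methoxy-1,2-phenylene diacetate | CC(=O)c1cc(OC)c(OC(C)=O)c(OC(C)=O)c1 | intermediate
8 | 2-(3,4-diacetoxy-5-methoxyphenyl)-6-(3-hydroxypropyl)-8-methoxychromenylium chloride (not isolated) | COc1cc(CCCO)cc2ccc(-c3cc(OC)c(OC(C)=O)c(OC(C)=O)c3)[o+]c12.[Cl-] | intermediate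
9 | 2-(3,4-diacetoxy-5-methoxyphenyl)-6-(3-acetoxypropyl)-8-methoxychromenylium chloride | COc1cc(CCCOC(C)=O)cc2ccc(-c3cc(OC)c(OC(C)=O)c(OC(C)=O)c3)[o+]c12.[Cl-] | intermediate
10 | racemic 3-[2-(3,4-diacetoxy-5-methoxyphenyl)-2-hydroperoxy-8-methoxy-2H-chromen-6-yl]propyl acetate (not isolated) | COc1cc(CCCOC(C)=O)cc2C=CC(OO)(c3cc(OC)c(OC(C)=O)c(OC(C)=O)c3)Oc12 | intermediate
11 | 4-(3-acetoxypropyl)-2-methoxy-6-(2-oxoethyl)phenyl 3,4-diacetoxy-5-methoxybenzoate (not isolated) | COc1cc(CCCOC(C)=O)cc(CC=O)c1OC(=O)c1cc(OC)c(OC(C)=O)c(OC(C)=O)c1 | intermediate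
12 | Mururin C triacetate, 2-(3,4-diacetoxy-5-methoxyphenyl)-5-(3-acetoxypropyl)-7-methoxybenzofuran-3-carbaldehyde | COc1cc(CCCOC(C)=O)cc2c(C=O)c(-c3cc(OC)c(OC(C)=O)c(OC(C)=O)c3)oc12 | intermediate
13 | Mururin C | COc1cc(-c2oc3c(OC)cc(CCCO)cc3c2C=O)cc(O)c1O | target

**Step count**
Total steps: 7. Longest linear sequence: 6 steps (acetovanillone 4 to 13 through steps 2, 3, 4, 5, 6 and 7); the ring A aldehyde 3 joins after one step.

**Steps most likely to fail**

1. Step 6. The peroxide adduct may rearrange by aryl instead of C3 migration, the aroyl ester may be hydrolysed before the carbon–carbon bond is closed, or the new aldehyde may be over-oxidised in a Dakin-type reaction.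
   - Fallback (sets out from 9, comes back at 12): the furan is built by a 1,2-aryl shift of the chalcone instead of a peroxide ring contraction.
   - Hydration of 9 in NaOAc-buffered aqueous MeCN at 50 °C should open the pyrylium ring to (E)-1-(3,4-diacetoxy-5-methoxyphenyl)-3-[5-(3-acetoxypropyl)-2-hydroxy-3-methoxyphenyl]prop-2-en-1-one F1.
   - MOMCl and iPr2NEt in CH2Cl2 should cap the phenol to give the methoxymethyl ether of that chalcone F2.
   - PhI(OH)OTs in HC(OMe)3 at rt, a trivalent-iodine oxidative rearrangement of the type used for isoflavones, should shift the electron-rich ring A aryl group from the β- to the α-carbon and give racemic 1-(3,4-diacetoxy-5-methoxyphenyl)-2-[5-(3-acetoxypropyl)-3-methoxy-2-(methoxymethoxy)phenyl]-3,3-dimethoxypropan-1-one F3.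
   - TsOH·H2O in (CF3)2CHOH at rt should then remove the methoxymethyl group, close the phenol oxygen onto the aryl ketone, aromatise the ring and unmask the acetal, to give 12.

2. Step 5. The deactivated diacetoxy ketone may condense slowly, and the water of condensation may strip aryl acetates, so that a mixture of partly acylated salts forms that does not precipitate cleanly.
   - Fallback (sets out from 3 and 6, comes back at 9): the free catechol ketone 6 is condensed with 3 in EtOAc–MeOH saturated with dry HCl at 0 °C to rt. The crystalline 2-(3,4-dihydroxy-5-methoxyphenyl)-6-(3-hydroxypropyl)-8-methoxychromenylium chloride F4 should drive the condensation by precipitating.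
   - The three hydroxyl groups are then acetylated without base in AcCl–Ac2O at 40 °C, so the pyrylium ring is not opened and the chloride counter-ion is kept, to give 9.

3. Step 3. Reductive loss of iodine and oxidative degradation of the catecholate in hot alkali may erode the hydroxylation.
   - Fallback (sets out from 4, comes back at 6): Duff formylation of 4 (hexamethylenetetramine, CF3CO2H, reflux; then aq. HCl) at the same ortho position should give 5-acetyl-2-hydroxy-3-methoxybenzaldehyde F5.
   - Dakin oxidation (H2O2 1.1 equiv, aq. NaOH, 0 °C, N2; then HCl) should convert its formyl group into the hydroxyl group of 6, the aldehyde reacting well before the para-acetyl group.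

**Further compounds**
F1 | step 6 | (E)-1-(3,4-diacetoxy-5-methoxyphenyl)-3-[5-(3-acetoxypropyl)-2-hydroxy-3-methoxyphenyl]prop-2-en-1-one | COc1cc(CCCOC(C)=O)cc(/C=C/C(=O)c2cc(OC)c(OC(C)=O)c(OC(C)=O)c2)c1O
F2 | step 6 | (E)-1-(3,4-diacetoxy-5-methoxyphenyl)-3-[5-(3-acetoxypropyl)-3-methoxy-2-(methoxymethoxy)phenyl]prop-2-en-1-one | COCOc1c(OC)cc(CCCOC(C)=O)cc1/C=C/C(=O)c1cc(OC)c(OC(C)=O)c(OC(C)=O)c1
F3 | step 6 | racemic 1-(3,4-diacetoxy-5-methoxyphenyl)-2-[5-(3-acetoxypropyl)-3-methoxy-2-(methoxymethoxy)phenyl]-3,3-dimethoxypropan-1-one | COC(OC)C(C(=O)c1cc(OC)c(OC(C)=O)c(OC(C)=O)c1)c1cc(CCCOC(C)=O)cc(OC)c1OCOC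
F4 | step 5 | 2-(3,4-dihydroxy-5-methoxyphenyl)-6-(3-hydroxypropyl)-8-methoxychromenylium chloride | COc1cc(CCCO)cc2ccc(-c3cc(OC)c(O)c(O)c3)[o+]c12.[Cl-]
F5 | step 3 | 5-acetyl-2-hydroxy-3-methoxybenzaldehyde | CC(=O)c1cc(C=O)c(O)c(OC)c1
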